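The constants used here were chosen freely; no experiment stands behind them.

4 questions stood on 3 flasks that differ in their free base.

| flask | electrophile | nucleophile | free base | scavenger | time |
|---|---|---|---|---|---|
| Friday's | 0.050 M | 3.00 equiv | 2.00 equiv | 1.20 equiv | 25 s |
| Sunday's | 0.050 M | 3.00 equiv | 4.00 equiv | 1.20 equiv | 25 s |
| Saturday's | 0.050 M | 3.00 equiv | 8.00 equiv | 1.20 equiv | 25 s |

    electrophile + nucleophile ⇌ acid set free + target (K1 = 0.39, k1 = 7.5 M⁻¹ s⁻¹)
    nucleophile + acid set free ⇌ protonated nucleophile, settled at all times (K2 = 100 M⁻¹)
    acid set free + free base ⇌ salt of the base, settled at all times (K3 = 5300 M⁻¹)
    nucleophile + acid set free ⇌ idle adduct, settled at all times (K4 = 3.3 M⁻¹)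
    acid set free + scavenger → scavenged by-product (k5 = 230 M⁻¹ s⁻¹)
    2 free base → homo dimer (k6 = 9.9 M⁻¹ s⁻¹)

- part of the electrophile that has reacted at the end, Friday's
- part of the electrophile that has reacted at the end, Sunday's
- part of the electrophile that has reacted at the end, Saturday's
- what raising the equivalents of free base from its lowest to its highest value here does to the part of the electrophile that has reacted (changes below 5 percentage points count as none) (no change / it falls / it rises)

- what is said of acid set free includes idle adduct
- a doubled species enters its step squared and goes two at a time
- run time (Friday's): 25 s

I reckoned by counting half-lives, and took the settings in turn.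

Nucleophile first. Each electrophile takes one, so I took [N]f, the charge less the electrophile charged, as a working level for the free nucleophile, setting aside what acid binds in steps 2 and 4, and held it there to get a pseudo-first-order half-life of step 1 going forward:

[N]f = 0.100 M

t½ = ln(2)/(k1[N]f) = 0.924 s

N = t/t½ = 27.1

I called N the half-life count: the forward half-lives of step 1 that fit into the run at the nucleophile's working level. The electrophile left is then its charge halved N times, so Friday's reacted part came to >99.9%. Fewer equivalents of nucleophile shrink N along with the working level.

Time enters N directly, and 27.1 half-lives already left me nothing to gain from waiting.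

Scavenger: its charge stands above the acid that step 1 can set free, and on charges the free acid's half-life by step 5, 0.0502 s, is shorter than t½.

Free base: N does not contain it, so Sunday's gave >99.9% and Saturday's >99.9%. Its first dimer half-life on charge is 0.505 s on Friday's flask, short against the run, and shorter still, 0.126 s, on Saturday's. I expected no change.

The forecast gave 99.7%, 99.6% and 99.5% for Friday's, Sunday's and Saturday's, and no change, holding that “The free base dimerises within seconds whatever its loading”. On Friday's flask it left 0.300% of the electrophile unreacted, and my count left less.

The simulation gave 99.7%, 99.7% and 99.7%: no change, the change being −0.017 percentage points. On Sunday's flask step 1, both ways together, relaxed at the end with a half-life of 0.407 s, short against the run, and 0.34% of the electrophile still stood. The figure from N = 27.1 lay 0.34 points from that flask. For a flask like Sunday's with 1.20 equiv of nucleophile, the working level drops to 10.0 mM and the count to 2.71, which gives 84.7% reacted. That flask reached 94.6%, with 21% of its nucleophile left.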